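C1 is the carboxyl carbon, the 1,2-dioxane ring is O1–O2–C3–C4–C5–C6 and the side chain runs C7–C14. Everything rests on disconnecting O1–C6. The feature exploited is the fully substituted ring carbon C6, which bears O1 and the one-carbon branch C7: it is read as a C6–C7 oxirane opened at C6. In one acid-mediated operation the C3 hydroperoxide of the precursor closes the dioxane ring, forms O1–C6 with inversion, fixes C6 from the oxirane configuration and frees C7 as a hydroxymethyl handle. The precursor is an acyclic (R)-2,2-disubstituted oxirane carrying the (3S)-hydroperoxide, the (4R)-ethyl branch and a silyl-protected C1 alcohol.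

Key step: step 14

Remark (naming): ring locants of the dioxane intermediates follow the target numbering above, so the carbon bearing the two-carbon arm is C3; TBDPS = tert-butyldiphenylsilyl, TES = triethylsilyl.
Remark (protecting group): the C1 oxygen is carried as a TBDPS ether, not a tert-butyldimethylsilyl ether, because it must pass PPTS/MeOH, KOH/H2O2 and CSA unchanged.
Remark (purchased reagents): ylide 11, thiol 31 and 1-bromopropane 32 are taken as commercial.

Step 1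
Reactants: 1 (S)-4-benzyl-1,3-oxazolidin-2-one; 2 butanoyl chloride
Product: 3 (4S)-4-benzyl-3-butanoyl-1,3-oxazolidin-2-one
Conditions: n-BuLi, THF, −78 °C; then 2, −78 → 0 °C
Reagents that add atoms: none
Why: N-acylation of the lithiated oxazolidinone by the acid chloride is the standard preparation of an Evans imide, and this one imide later serves as donor in both the aldol (step 4) and the alkylation (step 19).

Step 2
Reactants: 4 propane-1,3-diol
Product: 5 3-(TBDPS-oxy)propan-1-ol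
Conditions: NaH (1.0 equiv), THF, 0 °C → rt; then t-BuPh2SiCl (1.0 equiv), rt
Reagents that add atoms: tert-butyl(chloro)diphenylsilane, CC(C)(C)[Si](Cl)(c1ccccc1)c1ccccc1
Why: O-silylation of the monosodium alkoxide of a symmetrical diol should stop at the mono-ether, because the sparingly soluble mono-alkoxide reacts as it forms.

Step 3
Reactants: 5 3-(TBDPS-oxy)propan-1-ol
Product: 6 3-(TBDPS-oxy)propanal
Conditions: TEMPO (cat.), PhI(OAc)2, CH2Cl2, rt
Reagents that add atoms: none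
Why: Oxoammonium-mediated (TEMPO) oxidation takes a primary alcohol to the aldehyde without over-oxidation and leaves the silyl ether alone.

Step 4
Reactants: 3 (4S)-4-benzyl-3-butanoyl-1,3-oxazolidin-2-one; 6 3-(TBDPS-oxy)propanal
Product: 8 (4S)-4-benzyl-3-[(2S,3R)-5-(TBDPS-oxy)-2-ethyl-3-hydroxypentanoyl]-1,3-oxazolidin-2-one, via dibutylboron (Z)-enolate 7 (not isolated)
Conditions: Bu2BOTf, i-Pr2NEt, CH2Cl2, 0 °C; then 6, −78 → 0 °C; work-up pH 7 buffer, MeOH, 30% H2O2
Reagents that add atoms: none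
Why: Evans syn-aldol reaction, in which the (Z)-boron enolate reacts through a chair Zimmerman–Traxler transition state on the face away from the benzyl group; this sets C4 in its final sense and C3 as the (R)-carbinol, deliberately epimeric so that the SN2 step 13 delivers 3S.

Step 5
Reactants: 8 (4S)-4-benzyl-3-[(2S,3R)-5-(TBDPS-oxy)-2-ethyl-3-hydroxypentanoyl]-1,3-oxazolidin-2-one
Product: 9 (4S)-4-benzyl-3-[(2S,3R)-5-(TBDPS-oxy)-2-ethyl-3-(TES-oxy)pentanoyl]-1,3-oxazolidin-2-one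
Conditions: Et3SiOTf, 2,6-lutidine, CH2Cl2, −78 → 0 °C
Reagents that add atoms: triethylsilyl trifluoromethanesulfonate, CC[Si](CC)(CC)OS(=O)(=O)C(F)(F)F
Why: O-silylation of the secondary carbinol; TES survives hydride reagents and the epoxidation yet can later be removed by mild acid without loss of the primary TBDPS ether.

Step 6
Reactants: 9 (4S)-4-benzyl-3-[(2S,3R)-5-(TBDPS-oxy)-2-ethyl-3-(TES-oxy)pentanoyl]-1,3-oxazolidin-2-one
Product: 10 (2R,3R)-5-(TBDPS-oxy)-2-ethyl-3-(TES-oxy)pentan-1-ol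
Conditions: LiBH4, MeOH (1 equiv), THF, 0 °C
Reagents that add atoms: none
Why: Reductive cleavage of the imide at the exocyclic carbonyl gives the C5 primary alcohol without touching C3 or C4 and returns the auxiliary.

Step 7
Reactants: 10 (2R,3R)-5-(TBDPS-oxy)-2-ethyl-3-(TES-oxy)pentan-1-ol; 11 ethyl 2-(triphenylphosphoranylidene)butanoate
Product: 13 ethyl (2E,4R,5R)-7-(TBDPS-oxy)-2,4-diethyl-5-(TES-oxy)hept-2-enoate, via aldehyde 12 (not isolated)
Conditions: PhI(OAc)2, TEMPO (cat.), CH2Cl2, rt; then 11, 40 °C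
Reagents that add atoms: none
Why: TEMPO oxidation followed in the same flask by Wittig olefination with the α-ethyl stabilised ylide should give the (E)-trisubstituted enoate (ester trans to C4), and trapping the α-branched aldehyde at once protects C4 from epimerisation.

Step 8
Reactants: 13 ethyl (2E,4R,5R)-7-(TBDPS-oxy)-2,4-diethyl-5-(TES-oxy)hept-2-enoate
Product: 14 (2E,4R,5R)-7-(TBDPS-oxy)-2,4-diethyl-5-(TES-oxy)hept-2-en-1-ol
Conditions: i-Bu2AlH, CH2Cl2, −78 °C
Reagents that add atoms: none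
Why: 1,2-Reduction of the conjugated ester by i-Bu2AlH gives the allylic alcohol with the (E) geometry and both silyl ethers intact.

Step 9
Reactants: 14 (2E,4R,5R)-7-(TBDPS-oxy)-2,4-diethyl-5-(TES-oxy)hept-2-en-1-ol
Product: 15 [(2S,3S)-3-[(3R,4R)-6-(TBDPS-oxy)-4-(TES-oxy)hexan-3-yl]-2-ethyloxiran-2-yl]methanol
Conditions: Ti(OiPr)4 (0.3 equiv), L-(+)-diethyl tartrate (0.36 equiv), t-BuOOH, 4 Å molecular sieves, CH2Cl2, −20 °C
Reagents that add atoms: tert-butyl hydroperoxide, CC(C)(C)OO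
Why: Sharpless asymmetric epoxidation with the L-(+)-tartrate catalyst delivers oxygen to the face that makes C6 (S) here, as it does at C2 of (E)-allylic alcohols in general; this pairing opposes the allylic-strain preference of the C4 centre, so catalyst control is relied on, and the C5 centre formed alongside is erased in step 10.

Step 10
Reactants: 15 [(2S,3S)-3-[(3R,4R)-6-(TBDPS-oxy)-4-(TES-oxy)hexan-3-yl]-2-ethyloxiran-2-yl]methanol
Product: 16 (2R,4R,5R)-7-(TBDPS-oxy)-2,4-diethyl-5-(TES-oxy)heptane-1,2-diol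
Conditions: LiAlH4, THF, 0 → 40 °C
Reagents that add atoms: none
Why: Nucleophilic hydride opens the 2,3-epoxy alcohol by SN2 attack at C5, the only oxirane carbon that is not fully substituted, so the C6–O bond and the C6 configuration are kept (descriptor R by priority change) and the C5 stereocentre disappears.

Step 11
Reactants: 16 (2R,4R,5R)-7-(TBDPS-oxy)-2,4-diethyl-5-(TES-oxy)heptane-1,2-diol
Product: 17 (2R,4R,5R)-7-(TBDPS-oxy)-2,4-diethylheptane-1,2,5-triol
Conditions: PPTS (cat.), MeOH, 0 °C → rt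
Reagents that add atoms: none
Why: Acid-catalysed methanolysis removes the secondary triethylsilyl ether much faster than the bulky primary TBDPS ether, and does so before any acid-sensitive oxirane is present.

Step 12
Reactants: 17 (2R,4R,5R)-7-(TBDPS-oxy)-2,4-diethylheptane-1,2,5-triol
Product: 19 (2R)-2-[(2R,3R)-5-(TBDPS-oxy)-2-ethyl-3-(methanesulfonyloxy)pentyl]-2-ethyloxirane, via bis-mesylate 18 (not isolated)
Conditions: MsCl (2.3 equiv), Et3N, CH2Cl2, −20 °C; then MeOH, K2CO3, 0 °C → rt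
Reagents that add atoms: methanesulfonyl chloride, CS(=O)(=O)Cl
Why: Sulfonylation takes the primary C7 and secondary C3 hydroxyls and spares the tertiary one, whose alkoxide then displaces the adjacent primary mesylate in a 3-exo-tet Williamson closure that does not break the C6–O bond (retention at C6) and leaves the C3 mesylate for step 13.

Step 13
Reactants: 19 (2R)-2-[(2R,3R)-5-(TBDPS-oxy)-2-ethyl-3-(methanesulfonyloxy)pentyl]-2-ethyloxirane
Product: 20 (2R)-2-[(2R,3S)-5-(TBDPS-oxy)-2-ethyl-3-hydroperoxypentyl]-2-ethyloxirane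
Conditions: 50% aq. H2O2 (excess), KOH, MeOH/THF, 0 °C → rt
Reagents that add atoms: hydrogen peroxide, OO
Why: SN2 displacement of a secondary methanesulfonate by hydroperoxide anion, the classical synthesis of secondary alkyl hydroperoxides, inverts C3 from R to S; the oxirane offers this nucleophile only the C7 methylene next to a quaternary carbon and is expected to survive.

Step 14
Reactants: 20 (2R)-2-[(2R,3S)-5-(TBDPS-oxy)-2-ethyl-3-hydroperoxypentyl]-2-ethyloxirane
Product: 21 [(3S,4R,6S)-3-[2-(TBDPS-oxy)ethyl]-4,6-diethyl-1,2-dioxan-6-yl]methanol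
Conditions: camphorsulfonic acid (0.1–0.2 equiv), CH2Cl2, 0 °C → rt
Reagents that add atoms: none
Why: Protonation of the oxirane oxygen polarises the C6–O bond, and the terminal oxygen of the C3 hydroperoxide attacks C6 from the side opposite the departing oxygen in a borderline SN2 opening. The closest known reaction type is the acid-promoted intramolecular opening of epoxides by hydroperoxides at the more substituted carbon to give cyclic peroxides. The 1,2-dioxane closes in the 6-exo-tet mode through a chair with the C3 arm, the C4 ethyl and the C6 ethyl groups equatorial and the new hydroxymethyl group axial. C6 is the only new stereocentre and is dictated by the (R) configuration of the oxirane through inversion, not by any ring preference between ethyl and hydroxymethyl. The step needs attack at tertiary C6 (6-exo) over C7 (7-endo) and must avoid a free cation: acid activation loads the positive charge onto the tertiary carbon, the tether delivers the nucleophile in a non-polar solvent before ionisation or hydride shift can compete, and the TBDPS ether resists the acid.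

Step 15
Reactants: 21 [(3S,4R,6S)-3-[2-(TBDPS-oxy)ethyl]-4,6-diethyl-1,2-dioxan-6-yl]methanol
Product: 22 (3S,4R,6S)-3-[2-(TBDPS-oxy)ethyl]-4,6-diethyl-1,2-dioxane-6-carbaldehyde
Conditions: Dess–Martin periodinane, CH2Cl2, 0 °C → rt
Reagents that add atoms: none
Why: Dess–Martin oxidation converts the hindered primary alcohol to the aldehyde under neutral conditions that leave the dialkyl peroxide alone, and the product has no α-hydrogen and so cannot epimerise.

Step 16
Reactants: 22 (3S,4R,6S)-3-[2-(TBDPS-oxy)ethyl]-4,6-diethyl-1,2-dioxane-6-carbaldehyde; 11 ethyl 2-(triphenylphosphoranylidene)butanoate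
Product: 23 ethyl (2E)-3-[(3S,4R,6S)-3-[2-(TBDPS-oxy)ethyl]-4,6-diethyl-1,2-dioxan-6-yl]-2-ethylprop-2-enoate
Conditions: toluene, 60–80 °C
Reagents that add atoms: none
Why: Wittig olefination with the α-ethyl stabilised ylide should give the (E)-trisubstituted C7=C8 enoate (C6 trans to the ester carbon, the future C9), and the α-oxygenated aldehyde is activated enough to react on moderate heating that a dialkyl peroxide tolerates.

Step 17
Reactants: 23 ethyl (2E)-3-[(3S,4R,6S)-3-[2-(TBDPS-oxy)ethyl]-4,6-diethyl-1,2-dioxan-6-yl]-2-ethylprop-2-enoate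
Product: 24 (2E)-3-[(3S,4R,6S)-3-[2-(TBDPS-oxy)ethyl]-4,6-diethyl-1,2-dioxan-6-yl]-2-ethylprop-2-en-1-ol
Conditions: i-Bu2AlH, CH2Cl2, −78 °C
Reagents that add atoms: none
Why: 1,2-Reduction of the enoate by i-Bu2AlH at low temperature gives the allylic alcohol, conditions under which a hindered dialkyl peroxide is expected to persist.

Step 18
Reactants: 24 (2E)-3-[(3S,4R,6S)-3-[2-(TBDPS-oxy)ethyl]-4,6-diethyl-1,2-dioxan-6-yl]-2-ethylprop-2-en-1-ol
Product: 26 (3S,4R,6S)-6-[(1E)-2-(bromomethyl)but-1-en-1-yl]-3-[2-(TBDPS-oxy)ethyl]-4,6-diethyl-1,2-dioxane, via allylic mesylate 25 (not isolated)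
Conditions: MsCl, Et3N, THF, −40 °C; then LiBr, −40 → 0 °C
Reagents that add atoms: lithium bromide, [Li+].[Br-]
Why: Mesylation followed in the same flask by SN2 exchange with bromide gives the primary allylic bromide without allylic shift, and avoids phosphine-based brominations because phosphines can reduce O–O bonds.

Step 19
Reactants: 3 (4S)-4-benzyl-3-butanoyl-1,3-oxazolidin-2-one; 26 (3S,4R,6S)-6-[(1E)-2-(bromomethyl)but-1-en-1-yl]-3-[2-(TBDPS-oxy)ethyl]-4,6-diethyl-1,2-dioxane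
Product: 28 (4S)-4-benzyl-3-[(2R,4E)-4-{[(3S,4R,6S)-3-[2-(TBDPS-oxy)ethyl]-4,6-diethyl-1,2-dioxan-6-yl]methylidene}-2-ethylhexanoyl]-1,3-oxazolidin-2-one, via sodium (Z)-enolate 27 (not isolated)
Conditions: NaN(SiMe3)2 (0.95 equiv relative to 3), THF, −78 °C; then 26, −78 → −40 °C
Reagents that add atoms: none
Why: Evans asymmetric alkylation, in which the chelated sodium (Z)-enolate is alkylated by the reactive allylic bromide on the face opposite the benzyl group and so sets C10 as R; forming the enolate with a deficit of base before adding 26 keeps free amide away from the peroxide.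

Step 20
Reactants: 28 (4S)-4-benzyl-3-[(2R,4E)-4-{[(3S,4R,6S)-3-[2-(TBDPS-oxy)ethyl]-4,6-diethyl-1,2-dioxan-6-yl]methylidene}-2-ethylhexanoyl]-1,3-oxazolidin-2-one
Product: 29 (2R,4E)-4-{[(3S,4R,6S)-3-[2-(TBDPS-oxy)ethyl]-4,6-diethyl-1,2-dioxan-6-yl]methylidene}-2-ethylhexan-1-ol
Conditions: LiBH4, MeOH (1 equiv), THF, 0 °C
Reagents that add atoms: none
Why: Reductive cleavage of the imide gives the C11 primary alcohol and releases the auxiliary, and borohydride is not expected to reduce a dialkyl peroxide.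

Step 21
Reactants: 29 (2R,4E)-4-{[(3S,4R,6S)-3-[2-(TBDPS-oxy)ethyl]-4,6-diethyl-1,2-dioxan-6-yl]methylidene}-2-ethylhexan-1-ol
Product: 30 (2R,4E)-4-{[(3S,4R,6S)-3-[2-(TBDPS-oxy)ethyl]-4,6-diethyl-1,2-dioxan-6-yl]methylidene}-2-ethylhexanal
Conditions: Dess–Martin periodinane, CH2Cl2, 0 °C
Reagents that add atoms: none
Why: Dess–Martin oxidation gives the α-branched aldehyde under non-basic conditions that protect the C10 stereocentre, and the aldehyde is used at once.

Step 22
Reactants: 31 1-phenyl-1H-tetrazole-5-thiol; 32 1-bromopropane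
Product: 33 1-phenyl-5-(propylsulfanyl)-1H-tetrazole
Conditions: K2CO3, acetone, rt
Reagents that add atoms: none
Why: S-Alkylation of the thiolate by a primary bromide (SN2) gives the sulfide.

Step 23
Reactants: 33 1-phenyl-5-(propylsulfanyl)-1H-tetrazole
Product: 34 1-phenyl-5-(propane-1-sulfonyl)-1H-tetrazole
Conditions: 30% H2O2, (NH4)6Mo7O24·4H2O (cat.), EtOH, 0 °C → rt
Reagents that add atoms: hydrogen peroxide, OO
Why: Molybdate-catalysed oxidation with H2O2 takes the sulfide through the sulfoxide to the sulfone.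

Step 24
Reactants: 34 1-phenyl-5-(propane-1-sulfonyl)-1H-tetrazole; 30 (2R,4E)-4-{[(3S,4R,6S)-3-[2-(TBDPS-oxy)ethyl]-4,6-diethyl-1,2-dioxan-6-yl]methylidene}-2-ethylhexanal
Product: 36 (3S,4R,6S)-3-[2-(TBDPS-oxy)ethyl]-6-[(1E,4R,5E)-2,4-diethylocta-1,5-dien-1-yl]-4,6-diethyl-1,2-dioxane, via potassium sulfonyl carbanion 35 (not isolated)
Conditions: KN(SiMe3)2, DME, −60 °C; then 30, −60 °C → rt
Reagents that add atoms: none
Why: Julia–Kocienski olefination, in which addition of the metalated 1-phenyltetrazolyl sulfone, Smiles rearrangement and loss of SO2 and tetrazolate give the (E)-C11=C12 alkene, favoured by the potassium counter-ion in DME and by the α-branched aldehyde; metalating the sulfone first keeps free base away from C10–H and the peroxide.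

Step 25
Reactants: 36 (3S,4R,6S)-3-[2-(TBDPS-oxy)ethyl]-6-[(1E,4R,5E)-2,4-diethylocta-1,5-dien-1-yl]-4,6-diethyl-1,2-dioxane
Product: 37 2-[(3S,4R,6S)-6-[(1E,4R,5E)-2,4-diethylocta-1,5-dien-1-yl]-4,6-diethyl-1,2-dioxan-3-yl]ethan-1-ol
Conditions: Bu4NF, AcOH, THF, 0 °C → rt
Reagents that add atoms: none
Why: Fluoride cleaves the Si–O bond, and buffering with acetic acid keeps the medium from becoming basic enough to attack the C3–H next to the peroxide.

Step 26
Reactants: 37 2-[(3S,4R,6S)-6-[(1E,4R,5E)-2,4-diethylocta-1,5-dien-1-yl]-4,6-diethyl-1,2-dioxan-3-yl]ethan-1-ol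
Product: 39 2-[(3S,4R,6S)-6-[(1E,4R,5E)-2,4-diethylocta-1,5-dien-1-yl]-4,6-diethyl-1,2-dioxan-3-yl]acetic acid, via aldehyde 38 (not isolated)
Conditions: TEMPO (cat.), PhI(OAc)2 (2.5 equiv), MeCN/H2O, rt
Reagents that add atoms: water, O
Why: The oxoammonium salt from TEMPO oxidises the primary alcohol to the aldehyde, whose hydrate is oxidised again to the acid near neutral pH, so the β-peroxy aldehyde never meets base and the alkenes and peroxide should be untouched.

Compound list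
1 | (S)-4-benzyl-1,3-oxazolidin-2-one | O=C1N[C@@H](Cc2ccccc2)CO1 | starting material
2 | butanoyl chloride | CCCC(Cl)=O | starting material
3 | (4S)-4-benzyl-3-butanoyl-1,3-oxazolidin-2-one | CCCC(=O)N1[C@@H](Cc2ccccc2)COC1=O | intermediate
4 | propane-1,3-diol | OCCCO | starting material
5 | 3-(TBDPS-oxy)propan-1-ol | OCCCO[Si](c1ccccc1)(c1ccccc1)C(C)(C)C | intermediate
6 | 3-(TBDPS-oxy)propanal | O=CCCO[Si](c1ccccc1)(c1ccccc1)C(C)(C)C | intermediate
7 | dibutylboron (Z)-enolate of 3, (4S)-4-benzyl-3-[(1Z)-1-[(dibutylboranyl)oxy]but-1-en-1-yl]-1,3-oxazolidin-2-one | CC/C=C(\OB(CCCC)CCCC)N1[C@@H](Cc2ccccc2)COC1=O | intermediate (not isolated)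
8 | (4S)-4-benzyl-3-[(2S,3R)-5-(TBDPS-oxy)-2-ethyl-3-hydroxypentanoyl]-1,3-oxazolidin-2-one | O=C([C@@H](CC)[C@H](O)CCO[Si](c1ccccc1)(c1ccccc1)C(C)(C)C)N1[C@@H](Cc2ccccc2)COC1=O | intermediate
9 | (4S)-4-benzyl-3-[(2S,3R)-5-(TBDPS-oxy)-2-ethyl-3-(TES-oxy)pentanoyl]-1,3-oxazolidin-2-one | O=C([C@@H](CC)[C@H](O[Si](CC)(CC)CC)CCO[Si](c1ccccc1)(c1ccccc1)C(C)(C)C)N1[C@@H](Cc2ccccc2)COC1=O | intermediate
10 | (2R,3R)-5-(TBDPS-oxy)-2-ethyl-3-(TES-oxy)pentan-1-ol | OC[C@@H](CC)[C@H](O[Si](CC)(CC)CC)CCO[Si](c1ccccc1)(c1ccccc1)C(C)(C)C | intermediate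
11 | ethyl 2-(triphenylphosphoranylidene)butanoate | CCOC(=O)C(CC)=P(c1ccccc1)(c1ccccc1)c1ccccc1 | starting material
12 | (2S,3R)-5-(TBDPS-oxy)-2-ethyl-3-(TES-oxy)pentanal | O=C[C@@H](CC)[C@H](O[Si](CC)(CC)CC)CCO[Si](c1ccccc1)(c1ccccc1)C(C)(C)C | intermediate (not isolated)
13 | ethyl (2E,4R,5R)-7-(TBDPS-oxy)-2,4-diethyl-5-(TES-oxy)hept-2-enoate | CCOC(=O)/C(CC)=C/[C@@H](CC)[C@H](O[Si](CC)(CC)CC)CCO[Si](c1ccccc1)(c1ccccc1)C(C)(C)C | intermediate
14 | (2E,4R,5R)-7-(TBDPS-oxy)-2,4-diethyl-5-(TES-oxy)hept-2-en-1-ol | OC/C(CC)=C/[C@@H](CC)[C@H](O[Si](CC)(CC)CC)CCO[Si](c1ccccc1)(c1ccccc1)C(C)(C)C | intermediate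
15 | [(2S,3S)-3-[(3R,4R)-6-(TBDPS-oxy)-4-(TES-oxy)hexan-3-yl]-2-ethyloxiran-2-yl]methanol | OC[C@]1(CC)O[C@H]1[C@@H](CC)[C@H](O[Si](CC)(CC)CC)CCO[Si](c1ccccc1)(c1ccccc1)C(C)(C)C | intermediate
16 | (2R,4R,5R)-7-(TBDPS-oxy)-2,4-diethyl-5-(TES-oxy)heptane-1,2-diol | OC[C@@](O)(CC)C[C@@H](CC)[C@H](O[Si](CC)(CC)CC)CCO[Si](c1ccccc1)(c1ccccc1)C(C)(C)C | intermediate
17 | (2R,4R,5R)-7-(TBDPS-oxy)-2,4-diethylheptane-1,2,5-triol | OC[C@@](O)(CC)C[C@@H](CC)[C@H](O)CCO[Si](c1ccccc1)(c1ccccc1)C(C)(C)C | intermediate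
18 | (2R,4R,5R)-7-(TBDPS-oxy)-2,4-diethyl-2-hydroxyheptane-1,5-diyl dimethanesulfonate | CS(=O)(=O)OC[C@@](O)(CC)C[C@@H](CC)[C@H](OS(C)(=O)=O)CCO[Si](c1ccccc1)(c1ccccc1)C(C)(C)C | intermediate (not isolated)
19 | (2R)-2-[(2R,3R)-5-(TBDPS-oxy)-2-ethyl-3-(methanesulfonyloxy)pentyl]-2-ethyloxirane | O1C[C@@]1(CC)C[C@@H](CC)[C@H](OS(C)(=O)=O)CCO[Si](c1ccccc1)(c1ccccc1)C(C)(C)C | intermediate
20 | (2R)-2-[(2R,3S)-5-(TBDPS-oxy)-2-ethyl-3-hydroperoxypentyl]-2-ethyloxirane | O1C[C@@]1(CC)C[C@@H](CC)[C@H](CCO[Si](c1ccccc1)(c1ccccc1)C(C)(C)C)OO | intermediate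
21 | [(3S,4R,6S)-3-[2-(TBDPS-oxy)ethyl]-4,6-diethyl-1,2-dioxan-6-yl]methanol | OC[C@]1(CC)C[C@@H](CC)[C@H](CCO[Si](c2ccccc2)(c2ccccc2)C(C)(C)C)OO1 | intermediate
22 | (3S,4R,6S)-3-[2-(TBDPS-oxy)ethyl]-4,6-diethyl-1,2-dioxane-6-carbaldehyde | O=C[C@]1(CC)C[C@@H](CC)[C@H](CCO[Si](c2ccccc2)(c2ccccc2)C(C)(C)C)OO1 | intermediate
23 | ethyl (2E)-3-[(3S,4R,6S)-3-[2-(TBDPS-oxy)ethyl]-4,6-diethyl-1,2-dioxan-6-yl]-2-ethylprop-2-enoate | CCOC(=O)/C(CC)=C/[C@]1(CC)C[C@@H](CC)[C@H](CCO[Si](c2ccccc2)(c2ccccc2)C(C)(C)C)OO1 | intermediate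
24 | (2E)-3-[(3S,4R,6S)-3-[2-(TBDPS-oxy)ethyl]-4,6-diethyl-1,2-dioxan-6-yl]-2-ethylprop-2-en-1-ol | OC/C(CC)=C/[C@]1(CC)C[C@@H](CC)[C@H](CCO[Si](c2ccccc2)(c2ccccc2)C(C)(C)C)OO1 | intermediate
25 | (2E)-3-[(3S,4R,6S)-3-[2-(TBDPS-oxy)ethyl]-4,6-diethyl-1,2-dioxan-6-yl]-2-ethylprop-2-en-1-yl methanesulfonate | CS(=O)(=O)OC/C(CC)=C/[C@]1(CC)C[C@@H](CC)[C@H](CCO[Si](c2ccccc2)(c2ccccc2)C(C)(C)C)OO1 | intermediate (not isolated)
26 | (3S,4R,6S)-6-[(1E)-2-(bromomethyl)but-1-en-1-yl]-3-[2-(TBDPS-oxy)ethyl]-4,6-diethyl-1,2-dioxane | BrC/C(CC)=C/[C@]1(CC)C[C@@H](CC)[C@H](CCO[Si](c2ccccc2)(c2ccccc2)C(C)(C)C)OO1 | intermediate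
27 | sodium (Z)-enolate of 3, sodium (1Z)-1-[(4S)-4-benzyl-2-oxo-1,3-oxazolidin-3-yl]but-1-en-1-olate | CC/C=C(\[O-])N1[C@@H](Cc2ccccc2)COC1=O.[Na+] | intermediate (not isolated)
28 | (4S)-4-benzyl-3-[(2R,4E)-4-{[(3S,4R,6S)-3-[2-(TBDPS-oxy)ethyl]-4,6-diethyl-1,2-dioxan-6-yl]methylidene}-2-ethylhexanoyl]-1,3-oxazolidin-2-one | O=C([C@H](CC)C/C(CC)=C/[C@]1(CC)C[C@@H](CC)[C@H](CCO[Si](c2ccccc2)(c2ccccc2)C(C)(C)C)OO1)N1[C@@H](Cc2ccccc2)COC1=O | intermediate
29 | (2R,4E)-4-{[(3S,4R,6S)-3-[2-(TBDPS-oxy)ethyl]-4,6-diethyl-1,2-dioxan-6-yl]methylidene}-2-ethylhexan-1-ol | OC[C@H](CC)C/C(CC)=C/[C@]1(CC)C[C@@H](CC)[C@H](CCO[Si](c2ccccc2)(c2ccccc2)C(C)(C)C)OO1 | intermediate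
30 | (2R,4E)-4-{[(3S,4R,6S)-3-[2-(TBDPS-oxy)ethyl]-4,6-diethyl-1,2-dioxan-6-yl]methylidene}-2-ethylhexanal | O=C[C@H](CC)C/C(CC)=C/[C@]1(CC)C[C@@H](CC)[C@H](CCO[Si](c2ccccc2)(c2ccccc2)C(C)(C)C)OO1 | intermediate
31 | 1-phenyl-1H-tetrazole-5-thiol | Sc1nnnn1-c1ccccc1 | starting material
32 | 1-bromopropane | CCCBr | starting material
33 | 1-phenyl-5-(propylsulfanyl)-1H-tetrazole | CCCSc1nnnn1-c1ccccc1 | intermediate
34 | 1-phenyl-5-(propane-1-sulfonyl)-1H-tetrazole | CCCS(=O)(=O)c1nnnn1-c1ccccc1 | intermediate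
35 | potassium 1-[(1-phenyl-1H-tetrazol-5-yl)sulfonyl]propan-1-ide | CC[CH-]S(=O)(=O)c1nnnn1-c1ccccc1.[K+] | intermediate (not isolated)
36 | (3S,4R,6S)-3-[2-(TBDPS-oxy)ethyl]-6-[(1E,4R,5E)-2,4-diethylocta-1,5-dien-1-yl]-4,6-diethyl-1,2-dioxane | CC/C=C/[C@H](CC)C/C(CC)=C/[C@]1(CC)C[C@@H](CC)[C@H](CCO[Si](c2ccccc2)(c2ccccc2)C(C)(C)C)OO1 | intermediate
37 | 2-[(3S,4R,6S)-6-[(1E,4R,5E)-2,4-diethylocta-1,5-dien-1-yl]-4,6-diethyl-1,2-dioxan-3-yl]ethan-1-ol | CC/C=C/[C@H](CC)C/C(CC)=C/[C@]1(CC)C[C@@H](CC)[C@H](CCO)OO1 | intermediate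
38 | 2-[(3S,4R,6S)-6-[(1E,4R,5E)-2,4-diethylocta-1,5-dien-1-yl]-4,6-diethyl-1,2-dioxan-3-yl]acetaldehyde | CC/C=C/[C@H](CC)C/C(CC)=C/[C@]1(CC)C[C@@H](CC)[C@H](CC=O)OO1 | intermediate (not isolated)
39 | 2-[(3S,4R,6S)-6-[(1E,4R,5E)-2,4-diethylocta-1,5-dien-1-yl]-4,6-diethyl-1,2-dioxan-3-yl]acetic acid | CC/C=C/[C@H](CC)C/C(=C/[C@]1(CC)C[C@@H](CC)[C@H](CC(=O)O)OO1)CC | target

Total step count: 26. Longest linear sequence: 23 steps (steps 2–21, then 24–26, from propane-1,3-diol).

The three steps most likely to fail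

Step 13. What may go wrong: substitution at the β-branched secondary carbon may be slow, so that elimination of methanesulfonic acid, base-triggered collapse of the new hydroperoxide to the ketone, or attack of peroxide anion on the oxirane methylene takes over. Fallback: the peroxide would be brought in as a capped nucleophile. Setting out from mesylate 19, alkylation of 2-methoxyprop-2-yl hydroperoxide (CsOH·H2O, DMF, 0 °C → rt; SN2 with inversion) would give the peroxyketal (2R)-2-[(2R,3S)-5-(TBDPS-oxy)-2-ethyl-3-[(2-methoxypropan-2-yl)peroxy]pentyl]-2-ethyloxirane F1, which has no O–O–H to be deprotonated. Aqueous acetic acid in THF at 0 °C then hydrolyses the ketal, and the route is rejoined at hydroperoxide 20.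

Step 14. What may go wrong: the activated oxirane may undergo a 1,2-hydride shift to the aldehyde, ionise to a tertiary cation with loss of stereochemical fidelity at C6, or close at C7 to the seven-membered peroxide before the tethered hydroperoxide engages C6. Fallback: the order of the two C–O bond formations would be reversed. Setting out again from epoxy mesylate 19, a large excess of ethereal H2O2 with catalytic H3PMo12O40 would open the oxirane at C6 with inversion, the external nucleophile now being present in high concentration. This gives the tertiary hydroperoxide (2S,4R,5R)-7-(TBDPS-oxy)-2,4-diethyl-2-hydroperoxy-1-hydroxyheptan-5-yl methanesulfonate F2. KOt-Bu with 18-crown-6 in THF at 0 °C then lets the peroxide anion displace the C3 mesylate (6-exo-tet, inversion at C3), and the route is rejoined at dioxane 21.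

Step 9. What may go wrong: catalyst-controlled oxygen delivery must override the facial preference that allylic strain imposes through the C4 centre, so facial selectivity may be poor and turnover slow on the hindered trisubstituted alkene. Fallback: the alkene geometry would be inverted so that substrate and catalyst preferences coincide. Setting out from alcohol 10, oxidation as in step 7 gives aldehyde 12, which is condensed with methyl 2-[bis(2,2,2-trifluoroethoxy)phosphoryl]butanoate (KN(SiMe3)2, 18-crown-6, THF, −78 °C; Still–Gennari olefination). This would give methyl (2Z,4R,5R)-7-(TBDPS-oxy)-2,4-diethyl-5-(TES-oxy)hept-2-enoate F3, and i-Bu2AlH reduces it to (2Z,4R,5R)-7-(TBDPS-oxy)-2,4-diethyl-5-(TES-oxy)hept-2-en-1-ol F4. In the (Z) series the allylic strain lies between C4 and the hydroxymethyl group and exposes the face that leads to the required C6 configuration. Ti(OiPr)4/L-(+)-diethyl tartrate/t-BuOOH (now matched) or hydroxyl-directed VO(acac)2/t-BuOOH should therefore give [(2S,3R)-3-[(3R,4R)-6-(TBDPS-oxy)-4-(TES-oxy)hexan-3-yl]-2-ethyloxiran-2-yl]methanol F5, which differs from 15 only at C5. LiAlH4 opening at C5 removes that centre, and the route is rejoined at diol 16.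

Further compounds
F1 | step 13 | (2R)-2-[(2R,3S)-5-(TBDPS-oxy)-2-ethyl-3-[(2-methoxypropan-2-yl)peroxy]pentyl]-2-ethyloxirane | O1C[C@@]1(CC)C[C@@H](CC)[C@H](CCO[Si](c1ccccc1)(c1ccccc1)C(C)(C)C)OOC(C)(C)OC
F2 | step 14 | (2S,4R,5R)-7-(TBDPS-oxy)-2,4-diethyl-2-hydroperoxy-1-hydroxyheptan-5-yl methanesulfonate | OC[C@](OO)(CC)C[C@@H](CC)[C@H](OS(C)(=O)=O)CCO[Si](c1ccccc1)(c1ccccc1)C(C)(C)C
F3 | step 9 | methyl (2Z,4R,5R)-7-(TBDPS-oxy)-2,4-diethyl-5-(TES-oxy)hept-2-enoate | COC(=O)/C(CC)=C\[C@@H](CC)[C@H](O[Si](CC)(CC)CC)CCO[Si](c1ccccc1)(c1ccccc1)C(C)(C)C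
F4 | step 9 | (2Z,4R,5R)-7-(TBDPS-oxy)-2,4-diethyl-5-(TES-oxy)hept-2-en-1-ol | OC/C(CC)=C\[C@@H](CC)[C@H](O[Si](CC)(CC)CC)CCO[Si](c1ccccc1)(c1ccccc1)C(C)(C)C
F5 | step 9 | [(2S,3R)-3-[(3R,4R)-6-(TBDPS-oxy)-4-(TES-oxy)hexan-3-yl]-2-ethyloxiran-2-yl]methanol | OC[C@]1(CC)O[C@@H]1[C@@H](CC)[C@H](O[Si](CC)(CC)CC)CCO[Si](c1ccccc1)(c1ccccc1)C(C)(C)C
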